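**Retrosynthetic overview**

1. Feature: ring A carries OH on C1, the (CH2)12 bridge on C3 and the ether oxygen on C5. It is therefore a 5-alkylresorcinol mono-aryl ether, the dehydrogenated form of a 3-aryloxy-5-alkylcyclohex-2-en-1-one; the ether oxygen is O1 of ring B, flanked by the oxygens on C2 and C6.
2. Target 20 ⇒ (O-demethylation, dehydrogenation of ring A) macrocyclic vinylogous aryl ester 15 ⇒ (O–C3 bond, addition–elimination) chloroenone phenol 14.
3. 14 ⇒ 5-substituted cyclohexane-1,3-dione 12 ⇒ (Michael–Claisen) enone 7 + dimethyl malonate ⇒ (cross-metathesis) alkene 5 + methyl vinyl ketone ⇒ (B-alkyl Suzuki–Miyaura) aryl bromide 2 + tetradeca-1,13-diene.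
4. Ring order: ring B is bought; the carbocycle that becomes ring A is built in step 4; the 20-membered ring is closed in step 7; ring A is aromatised in step 8.

Key step: step 7

Remark: the target is achiral; the sp3 centre at C5 of the cyclohexenone surrogate of ring A (compounds 9 to 17) is carried as a racemate and disappears on aromatisation.

**Route**

Step 1
Reactants: 1 4-bromo-2,6-dimethoxyphenol
Product: 2 2-(benzyloxy)-5-bromo-1,3-dimethoxybenzene
Conditions: BnBr (1.2 equiv), K2CO3, DMF, 60 °C
Reagents that add atoms: benzyl bromide, BrCc1ccccc1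
Why: Williamson ether synthesis, in which the carbonate-generated phenoxide is O-alkylated by the reactive benzylic bromide despite its two flanking methoxy groups; the benzyl ether should survive every step up to its Lewis-acid cleavage in step 6.

Step 2
Reactants: 2 2-(benzyloxy)-5-bromo-1,3-dimethoxybenzene; 3 tetradeca-1,13-diene
Product: 5 2-(benzyloxy)-1,3-dimethoxy-5-(tetradec-13-en-1-yl)benzene, via B-(tetradec-13-enyl)-9-BBN 4 (not isolated)
Conditions: 3 (4 equiv), 9-BBN (1.2 equiv), THF, 0 °C to rt; then 2, PdCl2(dppf) (5 mol%), aq. K3PO4, DMF, 60 °C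
Reagents that add atoms: none
Why: Anti-Markovnikov hydroboration of one terminal alkene of the excess diene by 9-BBN (double hydroboration suppressed statistically), then B-alkyl Suzuki–Miyaura coupling with the unhindered aryl bromide, should attach to C4 of ring B a chain of twelve CH2 groups ending in a terminal alkene.

Step 3
Reactants: 5 2-(benzyloxy)-1,3-dimethoxy-5-(tetradec-13-en-1-yl)benzene; 6 but-3-en-2-one (methyl vinyl ketone)
Product: 7 (E)-16-[4-(benzyloxy)-3,5-dimethoxyphenyl]hexadec-3-en-2-one
Conditions: 6 (5 equiv), second-generation Hoveyda–Grubbs catalyst, RuCl2(H2IMes)(=CH-C6H4-2-OiPr) (3 mol%), CH2Cl2, 40 °C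
Reagents that add atoms: none
Why: Olefin cross-metathesis of a terminal alkene with an electron-poor vinyl ketone, which homodimerises only slowly, should give the E-enone selectively with loss of ethene.

Step 4
Reactants: 7 (E)-16-[4-(benzyloxy)-3,5-dimethoxyphenyl]hexadec-3-en-2-one; 8 dimethyl malonate
Product: 12 5-{12-[4-(benzyloxy)-3,5-dimethoxyphenyl]dodecyl}cyclohexane-1,3-dione, via Michael adduct 9 (not isolated), via cyclic keto ester 10 (not isolated), via keto acid 11 (not isolated)
Conditions: NaOMe (1.3 equiv), MeOH/THF, reflux; then aq. NaOH, reflux; then aq. HCl to pH 1, 70 °C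
Reagents that add atoms: none
Why: Michael addition of the malonate anion to the enone, Claisen (Dieckmann-type) closure of the methyl ketone enolate onto an ester, saponification and decarboxylation of the beta-keto acid build the six-membered 1,3-dione that stands in for ring A; the new sp3 centre at C5 forms as a racemate without control, which is harmless because step 8 makes it an aromatic carbon.

Step 5
Reactants: 12 5-{12-[4-(benzyloxy)-3,5-dimethoxyphenyl]dodecyl}cyclohexane-1,3-dione
Product: 13 5-{12-[4-(benzyloxy)-3,5-dimethoxyphenyl]dodecyl}-3-chlorocyclohex-2-en-1-one (racemic)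
Conditions: (COCl)2 (1.3 equiv), DMF (cat.), CH2Cl2, 0 °C to rt
Reagents that add atoms: oxalyl chloride, O=C(Cl)C(Cl)=O
Why: Vilsmeier-type activation of the enolised dione followed by chloride addition–elimination gives the vinylogous acid chloride, and the symmetry of the dione allows only one regioisomer.

Step 6
Reactants: 13 5-{12-[4-(benzyloxy)-3,5-dimethoxyphenyl]dodecyl}-3-chlorocyclohex-2-en-1-one
Product: 14 3-chloro-5-[12-(4-hydroxy-3,5-dimethoxyphenyl)dodecyl]cyclohex-2-en-1-one (racemic)
Conditions: BCl3 (2.5 equiv), C6HMe5 (3 equiv), CH2Cl2, −78 °C; sat. aq. NaHCO3 quench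
Reagents that add atoms: none
Why: Lewis-acid cleavage of the aryl benzyl ether by BCl3, with pentamethylbenzene as a non-basic benzyl cation scavenger, runs at −78 °C, where the flanking methyl ethers and the chloroenone should stay intact and ring B is shielded from C-benzylation.

Step 7
Reactants: 14 3-chloro-5-[12-(4-hydroxy-3,5-dimethoxyphenyl)dodecyl]cyclohex-2-en-1-one
Product: 15 macrocyclic 3-aryloxycyclohex-2-en-1-one (racemic; the oxygen on C3 is O1 of the 2,6-dimethoxy-1,4-phenylene ring B; a (CH2)12 chain joins C5 to C4 of ring B; 20-membered ring)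
Conditions: Cs2CO3 (5 equiv), MeCN (about 1 mM final), 60 °C, syringe-pump addition of 14 over 12 h
Reagents that add atoms: none
Why: The caesium 2,6-dimethoxyphenoxide of ring B adds in conjugate fashion to C3, the chlorine-bearing beta-carbon of the enone, and the enolate formed expels chloride to restore the enone as a vinylogous aryl ester (addition–elimination). The closest known reaction is the base-mediated etherification of phenols with 3-chlorocyclohex-2-enones, run here within one molecule under high dilution. The 20-membered ring closes in a 20-exo-trig mode, since the C2=C3 double bond lies outside the new ring. No stereocentre is created: C5 is already present as a racemate and the sp3 C3 of the adduct is transient. Attack through oxygen is enforced because both ortho positions and the para position of the phenoxide are substituted, the site of attack is unambiguous because only one carbon of the enone carries the leaving group, and cyclisation should win over oligomerisation through slow addition into dilute solution, helped by the flexible tether and the sp3 C4 and C5 of the ring A surrogate. No transition metal is involved, so the two flanking methoxy groups should only slow the attack and not block it.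

Step 8
Reactants: 15 macrocyclic 3-aryloxycyclohex-2-en-1-one
Product: 19 3^2,3^6-dimethoxy-2-oxa-1(1,3),3(1,4)-dibenzenacyclopentadecaphan-1^5-ol (macrocyclic diaryl ether with free OH on ring A and two OMe on ring B), via alpha-phenylselanyl ketone 16 (not isolated), via selenoxide 17 (not isolated), via cyclohexa-2,5-dienone 18 (not isolated)
Conditions: LiN(iPr)2 (LDA, 1.15 equiv), THF, −78 °C; PhSeCl (1.2 equiv), −78 °C; then AcOH, 30% H2O2 (2.5 equiv), 0 °C to rt
Reagents that add atoms: none
Why: Kinetic deprotonation of the vinylogous ester at C6 (the alpha-prime position), selenenylation and selenoxide syn-elimination towards the C5 hydrogen (alpha-selenenylation and selenoxide elimination) should give the cross-conjugated dienone, whose tautomerisation aromatises ring A and erases the C5 stereocentre.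

Step 9
Reactants: 19 3^2,3^6-dimethoxy-2-oxa-1(1,3),3(1,4)-dibenzenacyclopentadecaphan-1^5-ol
Product: 20 2-oxa-1(1,3),3(1,4)-dibenzenacyclopentadecaphane-1^5,3^2,3^6-triol (CNP0314249.0)
Conditions: BBr3 (6 equiv), CH2Cl2, −78 °C to rt; ice-water, then aq. NaHCO3
Reagents that add atoms: none
Why: BBr3 cleavage of aryl methyl ethers (Lewis acid–base adduct, then bromide attack at methyl) should free both hydroxyls of ring B, while the diaryl ether, the ring A phenol and the saturated bridge are inert.

**Compound list**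

1 | 4-bromo-2,6-dimethoxyphenol | COc1cc(Br)cc(OC)c1O | starting material
2 | 2-(benzyloxy)-5-bromo-1,3-dimethoxybenzene | COc1cc(Br)cc(OC)c1OCc1ccccc1 | intermediate
3 | tetradeca-1,13-diene | C=CCCCCCCCCCCC=C | starting material
4 | 9-(tetradec-13-en-1-yl)-9-borabicyclo[3.3.1]nonane | C=CCCCCCCCCCCCCB1C2CCCC1CCC2 | intermediate (not isolated)
5 | 2-(benzyloxy)-1,3-dimethoxy-5-(tetradec-13-en-1-yl)benzene | C=CCCCCCCCCCCCCc1cc(OC)c(OCc2ccccc2)c(OC)c1 | intermediate
6 | but-3-en-2-one (methyl vinyl ketone) | CC(=O)C=C | starting material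
7 | (E)-16-[4-(benzyloxy)-3,5-dimethoxyphenyl]hexadec-3-en-2-one | CC(=O)/C=C/CCCCCCCCCCCCc1cc(OC)c(OCc2ccccc2)c(OC)c1 | intermediate
8 | dimethyl malonate | COC(=O)CC(=O)OC | starting material
9 | dimethyl 2-{16-[4-(benzyloxy)-3,5-dimethoxyphenyl]-2-oxohexadecan-4-yl}propanedioate (racemic) | CC(=O)CC(CCCCCCCCCCCCc1cc(OC)c(OCc2ccccc2)c(OC)c1)C(C(=O)OC)C(=O)OC | intermediate (not isolated)
10 | methyl 6-{12-[4-(benzyloxy)-3,5-dimethoxyphenyl]dodecyl}-2,4-dioxocyclohexane-1-carboxylate (racemic, diastereomer mixture, as its sodium enolate in the flask) | COC(=O)C1C(CCCCCCCCCCCCc2cc(OC)c(OCc3ccccc3)c(OC)c2)CC(=O)CC1=O | intermediate (not isolated)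
11 | 6-{12-[4-(benzyloxy)-3,5-dimethoxyphenyl]dodecyl}-2,4-dioxocyclohexane-1-carboxylic acid (racemic, diastereomer mixture) | OC(=O)C1C(CCCCCCCCCCCCc2cc(OC)c(OCc3ccccc3)c(OC)c2)CC(=O)CC1=O | intermediate (not isolated)
12 | 5-{12-[4-(benzyloxy)-3,5-dimethoxyphenyl]dodecyl}cyclohexane-1,3-dione | O=C1CC(=O)CC(CCCCCCCCCCCCc2cc(OC)c(OCc3ccccc3)c(OC)c2)C1 | intermediate
13 | 5-{12-[4-(benzyloxy)-3,5-dimethoxyphenyl]dodecyl}-3-chlorocyclohex-2-en-1-one (racemic) | O=C1C=C(Cl)CC(CCCCCCCCCCCCc2cc(OC)c(OCc3ccccc3)c(OC)c2)C1 | intermediate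
14 | 3-chloro-5-[12-(4-hydroxy-3,5-dimethoxyphenyl)dodecyl]cyclohex-2-en-1-one (racemic) | O=C1C=C(Cl)CC(C1)CCCCCCCCCCCCc1cc(OC)c(O)c(OC)c1 | intermediate
15 | macrocyclic 3-aryloxycyclohex-2-en-1-one (racemic): O on C3 is O1 of ring B (2,6-dimethoxy-1,4-phenylene), C5 linked to C4 of ring B by (CH2)12 | O=C1C=C2CC(C1)CCCCCCCCCCCCc1cc(OC)c(O2)c(OC)c1 | intermediate
16 | 6-(phenylselanyl) derivative of 15 (selenium on the CH2 between C=O and C5; racemic, diastereomer mixture) | O=C1C=C2CC(CCCCCCCCCCCCc3cc(OC)c(O2)c(OC)c3)C1[Se]c1ccccc1 | intermediate (not isolated)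
17 | selenoxide of 16 (diastereomer mixture) | O=C1C=C2CC(CCCCCCCCCCCCc3cc(OC)c(O2)c(OC)c3)C1[Se](=O)c1ccccc1 | intermediate (not isolated)
18 | macrocyclic 3-aryloxy-5-alkylcyclohexa-2,5-dien-1-one (C4 is CH2; keto tautomer of 19) | O=C1C=C2CC(CCCCCCCCCCCCc3cc(OC)c(O2)c(OC)c3)=C1 | intermediate (not isolated)
19 | 3^2,3^6-dimethoxy-2-oxa-1(1,3),3(1,4)-dibenzenacyclopentadecaphan-1^5-ol | Oc1cc2cc(c1)Oc1c(OC)cc(cc1OC)CCCCCCCCCCCC2 | intermediate
20 | 2-oxa-1(1,3),3(1,4)-dibenzenacyclopentadecaphane-1^5,3^2,3^6-triol (CNP0314249.0) | Oc1cc2cc(c1)Oc1c(O)cc(cc1O)CCCCCCCCCCCC2 | target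

**Step count**

Total steps: 9. Longest linear sequence: 9 (steps 1 to 9 from compound 1).

**Steps most likely to fail**

Step 7 (key macrocyclisation). The closure by the hindered phenoxide may be slow, so that intermolecular addition–elimination (oligomer growth) or base-induced decay of the chloroenone outruns it. The fallback forms the O–C3 bond intermolecularly and closes the 20-membered ring at the aryl–CH2 bond instead. It sets out from diene 3 and comes back at 15.
- Cross-metathesis of excess 3 with 6 (second-generation Hoveyda–Grubbs catalyst, CH2Cl2, 40 °C) should give (E)-hexadeca-3,15-dien-2-one F1.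
- Treatment with 8 under the conditions of step 4 leads through dimethyl 2-(2-oxohexadec-15-en-4-yl)propanedioate F2, methyl 6-(dodec-11-en-1-yl)-2,4-dioxocyclohexane-1-carboxylate F3 and 6-(dodec-11-en-1-yl)-2,4-dioxocyclohexane-1-carboxylic acid F4 to 5-(dodec-11-en-1-yl)cyclohexane-1,3-dione F5.
- Oxalyl chloride with catalytic DMF gives 3-chloro-5-(dodec-11-en-1-yl)cyclohex-2-en-1-one F6.
- Intermolecular etherification of F6 with phenol 1 (Cs2CO3, MeCN, 60 °C) gives 3-(4-bromo-2,6-dimethoxyphenoxy)-5-(dodec-11-en-1-yl)cyclohex-2-en-1-one F7.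
- 9-BBN in THF hydroborates the terminal alkene, in preference to the ester-like vinylogous carbonyl, to give 3-(4-bromo-2,6-dimethoxyphenoxy)-5-[12-(9-borabicyclo[3.3.1]nonan-9-yl)dodecyl]cyclohex-2-en-1-one F8.
- Slow addition of F8 to PdCl2(dppf) and K3PO4 in DMF/THF at 60 °C (about 2 mM) closes the ring by intramolecular B-alkyl Suzuki–Miyaura coupling and returns to 15.

Step 8 (aromatisation). Electrophilic selenium by-products or the peroxide may attack the electron-rich phenol as it forms, or the selenoxide may lack a syn hydrogen at C5 and stall. The fallback is a Saegusa–Ito oxidation, which avoids both selenium and peroxide. It sets out from 15 and comes back at 19.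
- The kinetic enolate (LDA, THF, −78 °C) is trapped with TMSCl to give the trimethylsilyl dienol ether of 15 (C6=C1(OSiMe3)–C2=C3(OAr) diene) F9.
- Pd(OAc)2 (1.1 equiv) in MeCN at rt converts F9 through dienone 18 into 19.

Step 6 (debenzylation beside the chloroenone). The Lewis acid may activate the vinylogous acid chloride towards Friedel–Crafts-type attack by the scavenger or ring B, or a flanking methyl ether may be lost. The fallback removes the benzyl group before the chloride is installed. It sets out from 12 and comes back at 14.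
- Hydrogenolysis of 12 (H2, Pd/C, EtOAc/MeOH, rt) should give 5-[12-(4-hydroxy-3,5-dimethoxyphenyl)dodecyl]cyclohexane-1,3-dione F10.
- (COCl)2 (1.05 equiv) with catalytic DMF in CH2Cl2 at −20 °C should chlorinate the acidic, enolised dione ahead of the hindered phenol and give 14 directly.

**Further compounds**

F1 | step 7 | (E)-hexadeca-3,15-dien-2-one | CC(=O)/C=C/CCCCCCCCCCC=C
F2 | step 7 | dimethyl 2-(2-oxohexadec-15-en-4-yl)propanedioate | CC(=O)CC(CCCCCCCCCCC=C)C(C(=O)OC)C(=O)OC
F3 | step 7 | methyl 6-(dodec-11-en-1-yl)-2,4-dioxocyclohexane-1-carboxylate | COC(=O)C1C(CCCCCCCCCCC=C)CC(=O)CC1=O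
F4 | step 7 | 6-(dodec-11-en-1-yl)-2,4-dioxocyclohexane-1-carboxylic acid | OC(=O)C1C(CCCCCCCCCCC=C)CC(=O)CC1=O
F5 | step 7 | 5-(dodec-11-en-1-yl)cyclohexane-1,3-dione | O=C1CC(=O)CC(CCCCCCCCCCC=C)C1
F6 | step 7 | 3-chloro-5-(dodec-11-en-1-yl)cyclohex-2-en-1-one | O=C1C=C(Cl)CC(CCCCCCCCCCC=C)C1
F7 | step 7 | 3-(4-bromo-2,6-dimethoxyphenoxy)-5-(dodec-11-en-1-yl)cyclohex-2-en-1-one | O=C1C=C(Oc2c(OC)cc(Br)cc2OC)CC(CCCCCCCCCCC=C)C1
F8 | step 7 | 3-(4-bromo-2,6-dimethoxyphenoxy)-5-[12-(9-borabicyclo[3.3.1]nonan-9-yl)dodecyl]cyclohex-2-en-1-one | O=C1C=C(Oc2c(OC)cc(Br)cc2OC)CC(CCCCCCCCCCCCB2C3CCCC2CCC3)C1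
F9 | step 8 | trimethylsilyl dienol ether of 15 (C6=C1(OSiMe3)–C2=C3(OAr) diene) | C[Si](C)(C)OC1=CC(CCCCCCCCCCCCc3cc(OC)c(O2)c(OC)c3)CC2=C1
F10 | step 6 | 5-[12-(4-hydroxy-3,5-dimethoxyphenyl)dodecyl]cyclohexane-1,3-dione | O=C1CC(=O)CC(CCCCCCCCCCCCc2cc(OC)c(O)c(OC)c2)C1
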